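**Retrosynthetic overview**
- The strategy rests on the exocyclic methylene on C10 of the seven-membered ring, flanked by ring-fusion carbon C9 and by C1H2 with C2 next to it. This is the footprint of a type 2 carbonyl-ene reaction between an isopropenyl group on C9 and an aldehyde carbon C2 (new bond C1–C2).
- The 2,7-dioxabicyclo[3.2.1]octan-3-one is cut back to a C8–CH2–CHO arm and hydroxy diester 30: haloacetal radical cyclisation (C14–C13), acylal lactonisation (O–C15), then α-acetoxylation at C12.
- The cis-cyclopentane 18 comes from enone 12 by conjugate prenylsilane addition (C5–C4) and kinetic protonation at C9. Enone 12 comes from (S)-2-allyl-2-methylcyclopentanone, whose C8 quaternary centre is set by asymmetric decarboxylative allylation.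
- Order of ring formation: five-membered carbocycle (from 1), seven-membered carbocycle (step 12), tetrahydrofuran (step 23), δ-lactone (step 24).

Key step: step 12

Remark on the chemistry (assumptions):
- Labels used here: hydroazulene C1–C10 (C10 carries =CH2, C4 the gem-dimethyl group, C5/C9 are the ring-fusion carbons, C8 the quaternary carbon); bicycle C14 (on C8), C15 (acetal carbon), C13, C12 (acetoxy carbon), C11 (lactone C=O), C16 (carbon bearing CO2Me).
- (R)-But-3-ene-1,2-diol is taken as a commercial single enantiomer.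
- The (S)-PHOX ligand is assumed, by analogy with six-ring substrates, to give the (S)-ketone; otherwise its enantiomer is used.
- Both C2 epimers of 19 and 20 are carried on together.

**Step 1**
Reactants: 1 methyl 2-oxocyclopentane-1-carboxylate; 2 prop-2-en-1-ol (allyl alcohol)
Product: 3 allyl 2-oxocyclopentane-1-carboxylate
Conditions: DMAP (cat.), toluene, reflux, 4 Å sieves (MeOH removal)
Reagents that add atoms: none
Why: DMAP-catalysed transesterification of a β-keto ester exchanges the methyl for the allyl ester while methanol is removed from the equilibrium.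

**Step 2**
Reactants: 3 allyl 2-oxocyclopentane-1-carboxylate
Product: 4 allyl 1-methyl-2-oxocyclopentane-1-carboxylate (racemic)
Conditions: MeI, K2CO3, acetone, reflux
Reagents that add atoms: iodomethane, CI
Why: C-alkylation of the doubly activated β-keto ester enolate installs the future C8 methyl group, and the racemic centre is erased in step 3.

**Step 3**
Reactants: 4 allyl 1-methyl-2-oxocyclopentane-1-carboxylate
Product: 5 (S)-2-allyl-2-methylcyclopentan-1-one
Conditions: Pd2(dba)3 (cat.), (S)-(CF3)3-t-BuPHOX (cat.), toluene, 25 °C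
Reagents that add atoms: none
Why: Enantioselective decarboxylative Tsuji allylation, in which the palladium enolate and the allyl fragment formed by loss of CO2 recombine inside the chiral ligand pocket and so set the C8 quaternary centre.

**Step 4**
Reactants: 5 (S)-2-allyl-2-methylcyclopentan-1-one
Product: 6 (5S)-5-allyl-5-methylcyclopent-1-en-1-yl trifluoromethanesulfonate
Conditions: LiN(SiMe3)2, THF, −78 °C; PhNTf2, −78 → 0 °C
Reagents that add atoms: N-phenylbis(trifluoromethanesulfonimide), O=S(=O)(N(c1ccccc1)S(=O)(=O)C(F)(F)F)C(F)(F)F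
Why: Enol triflate formation is regiodefined because only the methylene that becomes C5 can enolise, giving the C9=C5 vinyl triflate.

**Step 5**
Reactants: 6 (5S)-5-allyl-5-methylcyclopent-1-en-1-yl trifluoromethanesulfonate
Product: 8 2-[(1S)-1-methyl-2-(trifluoromethanesulfonyloxy)cyclopent-2-en-1-yl]ethan-1-ol, via aldehyde 7 (not isolated)
Conditions: O3, CH2Cl2, −78 °C; PPh3, −78 °C → rt; NaBH4, MeOH, 0 °C
Reagents that add atoms: ozone, [O-][O+]=O
Why: Ozonolysis with reductive work-up cleaves the electron-rich terminal alkene much faster than the triflate-deactivated enol double bond, and NaBH4 reduces the aldehyde without touching the vinyl triflate.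

**Step 6**
Reactants: 8 2-[(1S)-1-methyl-2-(trifluoromethanesulfonyloxy)cyclopent-2-en-1-yl]ethan-1-ol
Product: 9 (5S)-5-[2-(tert-butyldiphenylsilyloxy)ethyl]-5-methylcyclopent-1-en-1-yl trifluoromethanesulfonate
Conditions: TBDPSCl, imidazole, DMF, rt
Reagents that add atoms: tert-butyl(chloro)diphenylsilane, CC(C)(C)[Si](Cl)(c1ccccc1)c1ccccc1
Why: Imidazole-promoted silylation of the primary alcohol gives a TBDPS ether that withstands TiCl4, Me2AlCl and the radical steps that follow.

**Step 7**
Reactants: 9 (5S)-5-[2-(tert-butyldiphenylsilyloxy)ethyl]-5-methylcyclopent-1-en-1-yl trifluoromethanesulfonate; 10 tributyl(1-ethoxyvinyl)stannane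
Product: 12 1-{(5S)-5-[2-(tert-butyldiphenylsilyloxy)ethyl]-5-methylcyclopent-1-en-1-yl}ethan-1-one, via dienyl ether 11 (not isolated)
Conditions: Pd(PPh3)4 (cat.), LiCl, THF, 65 °C; then 1 M HCl, THF, rt
Reagents that add atoms: water, O
Why: Stille coupling of the vinyl triflate with the α-ethoxyvinylstannane followed by acid hydrolysis of the enol ether unmasks the acetyl group and gives the C5=C9–C10 enone.

**Step 8**
Reactants: 12 1-{(5S)-5-[2-(tert-butyldiphenylsilyloxy)ethyl]-5-methylcyclopent-1-en-1-yl}ethan-1-one; 13 trimethyl(3-methylbut-2-en-1-yl)silane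
Product: 14 1-{(1R,2R,5S)-5-[2-(tert-butyldiphenylsilyloxy)ethyl]-5-methyl-2-(2-methylbut-3-en-2-yl)cyclopentyl}ethan-1-one (acetyl, tert-alkyl group and C8 methyl all cis)
Conditions: TiCl4, CH2Cl2, −78 °C; MeOH then aq NaHCO3 at −78 °C
Reagents that add atoms: none
Why: In this Hosomi–Sakurai conjugate addition the γ-carbon of the prenylsilane attacks C5 of the TiCl4-activated enone and creates the C4 quaternary carbon, attack being expected anti to the larger silyloxyethyl arm on C8 (held pseudo-axial by allylic strain with the complexed acetyl group), while cold protonation of the titanium enolate from the face opposite the new tert-alkyl group sets the C9 acetyl cis to it.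

**Step 9**
Reactants: 14 the cis ketone
Product: 15 tert-butyl{2-[1-methyl-3-(2-methylbut-3-en-2-yl)-2-(prop-1-en-2-yl)cyclopentyl]ethoxy}diphenylsilane (configuration as in 14)
Conditions: Tebbe reagent Cp2Ti(μ-CH2)(μ-Cl)AlMe2, pyridine (cat.), THF/toluene, −40 → 0 °C
Reagents that add atoms: Tebbe reagent, C[Al-]1(C)C[Ti]([Cl+]1)(C1C=CC=C1)C1C=CC=C1
Why: Tebbe methylenation is a non-basic carbonyl olefination through the titanocene methylidene, so the hindered and epimerisable methyl ketone becomes the isopropenyl group without loss of the C9 configuration.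

**Step 10**
Reactants: 15 the isopropenyl vinyl compound
Product: 17 3-methyl-3-[cyclopentyl]butan-1-ol (primary C2 alcohol, ring substituents as in 15), via catechol boronate 16 (not isolated)
Conditions: catecholborane, RhCl(PPh3)3 (cat.), THF, rt; then NaOH, H2O2, 0 °C
Reagents that add atoms: catecholborane, [H]B1Oc2ccccc2O1; hydrogen peroxide, OO
Why: Rhodium-catalysed hydroboration strongly prefers the monosubstituted vinyl group over the hindered 1,1-disubstituted isopropenyl group and places boron on the terminal carbon, so oxidation gives the primary alcohol.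

**Step 11**
Reactants: 17 the primary alcohol
Product: 18 3-methyl-3-[cyclopentyl]butanal, the ene precursor (isopropenyl on C9 and 2-methyl-4-oxobutan-2-yl arm on C5 cis, C8 methyl cis to both, silyloxyethyl arm trans)
Conditions: Dess–Martin periodinane, NaHCO3, CH2Cl2, 0 °C → rt
Reagents that add atoms: none
Why: Dess–Martin oxidation gives the aldehyde under buffered conditions that leave the isopropenyl group and the silyl ether untouched.

**Step 12**
Reactants: 18 the isopropenyl aldehyde
Product: 19 8-[2-(tert-butyldiphenylsilyloxy)ethyl]-4,4,8-trimethyl-10-methylene-cis-hydroazulen-2-ol (5-H and 9-H cis to each other and to the C8 side chain, C8 methyl on the other face; both C2 epimers)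
Conditions: Me2AlCl (2 equiv), CH2Cl2, −78 → −20 °C; aq potassium sodium tartrate
Reagents that add atoms: none
Why: Me2AlCl activates the aldehyde, C1 (the terminal carbon of the isopropenyl group) attacks C2, and a hydrogen of the allylic methyl passes to oxygen through a six-membered ene transition state (or a short-lived C10 cation), so the double bond ends exocyclic on C10. The closest known reaction type is the Me2AlCl-promoted type 2 intramolecular carbonyl-ene cyclisation of 6-methylhept-6-enals to 3-methylenecycloheptanols. The seven-membered ring closes in a mode that is exo at the carbonyl and endo at the ene double bond. The only new stereocentre, the C2 carbinol, is uncontrolled and is removed in steps 13 and 14, while C5, C8 and C9 are untouched. The step needs the ene pathway to win over chloride capture, proton loss toward C9 and intermolecular reaction: Me2AlCl removes the transferred proton as methane, the C9 hydrogen cannot reach the carbonyl oxygen in the type 2 geometry, and the cis arrangement of the two arms together with the C4 gem-dimethyl group holds C1 and C2 close.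

**Step 13**
Reactants: 19 the hydroazulenol
Product: 20 O-(hydroazulen-2-yl) 1H-imidazole-1-carbothioate (skeleton as in 19)
Conditions: 1,1′-thiocarbonyldiimidazole, DMAP (cat.), 1,2-dichloroethane, 70 °C
Reagents that add atoms: 1,1′-thiocarbonyldiimidazole, S=C(n1ccnc1)n1ccnc1
Why: Thioacylation of the secondary alcohol gives the thiocarbonyl derivative needed for Barton–McCombie deoxygenation, and both C2 epimers react alike.

**Step 14**
Reactants: 20 the thiocarbonylimidazolide
Product: 21 tert-butyl[2-(4,4,8-trimethyl-10-methylene-cis-hydroazulen-8-yl)ethoxy]diphenylsilane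
Conditions: Bu3SnH, AIBN (cat.), toluene, 100 °C
Reagents that add atoms: none
Why: In this Barton–McCombie deoxygenation the stannyl radical adds to the thiocarbonyl, β-scission gives the secondary C2 radical, and this takes hydrogen from Bu3SnH faster than it can rearrange through the strained three-membered pathway onto the exocyclic alkene.

**Step 15**
Reactants: 21 the silyl ether
Product: 22 2-(4,4,8-trimethyl-10-methylene-cis-hydroazulen-8-yl)ethan-1-ol
Conditions: Bu4NF, THF, rt
Reagents that add atoms: none
Why: Fluoride-induced desilylation frees the primary alcohol of the C8 arm.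

**Step 16**
Reactants: 22 the primary alcohol
Product: 23 2-(4,4,8-trimethyl-10-methylene-cis-hydroazulen-8-yl)acetaldehyde
Conditions: Dess–Martin periodinane, NaHCO3, CH2Cl2, rt
Reagents that add atoms: none
Why: Dess–Martin oxidation reaches the β-quaternary aldehyde without acid, so the exocyclic methylene is not isomerised.

**Step 17**
Reactants: 23 the aldehyde
Product: 24 the dimethyl acetal of 23
Conditions: HC(OMe)3, PPTS (cat.), MeOH, rt
Reagents that add atoms: trimethyl orthoformate, COC(OC)OC; methanol, CO
Why: Acid-catalysed acetalisation with the orthoformate as water scavenger uses an acid too weak to protonate the 1,1-disubstituted alkene.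

**Step 18**
Reactants: 24 the dimethyl acetal
Product: 25 8-(2-methoxyethenyl)-4,4,8-trimethyl-10-methylene-cis-hydroazulene (methyl enol ether, E/Z mixture)
Conditions: Me3SiOTf, iPr2NEt, CH2Cl2, −20 °C → rt
Reagents that add atoms: none
Why: Silyl triflate–amine elimination of methanol from the acetal (oxocarbenium formation, then deprotonation at C14) gives the enol ether, and both geometric isomers converge later at the planar C14 radical.

**Step 19**
Reactants: 26 (R)-but-3-ene-1,2-diol; 27 tert-butyl acrylate
Product: 28 tert-butyl (R,E)-4,5-dihydroxypent-2-enoate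
Conditions: second-generation Hoveyda–Grubbs catalyst RuCl2(H2IMes)(=CH-C6H4-2-OiPr) (cat.), CH2Cl2, 40 °C
Reagents that add atoms: none
Why: Olefin cross-metathesis between the terminal allylic diol and the electron-poor acrylate gives the (E)-enoate with loss of ethene and does not involve the carbinol centre.

**Step 20**
Reactants: 28 tert-butyl (R,E)-4,5-dihydroxypent-2-enoate
Product: 29 (R,E)-5-tert-butoxy-2-hydroxy-5-oxopent-3-enoic acid
Conditions: TEMPO (cat.), PhI(OAc)2, MeCN/H2O, rt
Reagents that add atoms: water, O
Why: Nitroxyl-catalysed oxidation is selective for the primary hydroxyl and carries it through the aldehyde hydrate to the acid, leaving the secondary carbinol and its configuration intact.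

**Step 21**
Reactants: 29 the hydroxy acid
Product: 30 1-tert-butyl 5-methyl (R,E)-4-hydroxypent-2-enedioate
Conditions: Me3SiCHN2, MeOH/toluene, 0 °C
Reagents that add atoms: (trimethylsilyl)diazomethane, C[Si](C)(C)C=[N+]=[N-]
Why: Diazoalkane O-methylation of the carboxylic acid is fast and selective over the secondary alcohol.

**Step 22**
Reactants: 25 the methyl enol ether; 30 1-tert-butyl 5-methyl (R,E)-4-hydroxypent-2-enedioate
Product: 31 mixed iodoacetal C8–CH(I)–CH(OMe)–O–CH(CO2Me)–CH=CH–CO2tBu (mixture at C14 and C15, C16 R)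
Conditions: NIS, CH2Cl2, −40 → 0 °C
Reagents that add atoms: N-iodosuccinimide, O=C1CCC(=O)N1I
Why: Iodoetherification, the first half of the Ueno–Stork sequence, puts iodine on C14 of the enol ether, which is far more nucleophilic than the exocyclic alkene, and alcohol 30 captures the oxocarbenium ion.

**Step 23**
Reactants: 31 the iodoacetal
Product: 32 methyl 2-methoxytetrahydrofuran-5-carboxylate bearing the hydroazulen-8-yl group on C14 and CH2CO2tBu on C13 (C14/C13 cis, C13/C16 trans, both C15 epimers)
Conditions: Bu3SnH (slow addition), AIBN (cat.), toluene, 80 °C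
Reagents that add atoms: none
Why: In this Ueno–Stork 5-exo-trig radical cyclisation the C14 radical adds to the acrylate β-carbon C13 and the α-ester radical is reduced by the stannane; the pseudo-equatorial C16 ester in the chair-like transition state places the new side chain trans to it, and the C14/C13 relation is expected to follow the cis preference of 1-substituted hexenyl radicals, which is the least secure point of the route.

**Step 24**
Reactants: 32 the tetrahydrofuran acetal
Product: 33 methyl 3-oxo-2,7-dioxabicyclo[3.2.1]octane-6-carboxylate with the hydroazulen-8-yl group on the one-carbon bridge C14 (syn to the lactone bridge, ester exo)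
Conditions: Me3SiOTf, 2,6-lutidine, CH2Cl2, −20 → 0 °C
Reagents that add atoms: none
Why: The silyl triflate converts the tert-butyl ester into the silyl ester and ionises the methyl acetal, and the C15 oxocarbenium ion is captured by the carboxylate of the cis C13 side chain (lactonisation to the bicyclic acylal), so both acetal epimers converge while the lutidine buffer protects the exocyclic alkene.

**Step 25**
Reactants: 33 the bicyclic lactone
Product: 34 the C12 endo α-hydroxy lactone
Conditions: LiN(SiMe3)2, THF, −78 °C; 2-(phenylsulfonyl)-3-phenyloxaziridine, −78 °C; aq work-up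
Reagents that add atoms: 2-(phenylsulfonyl)-3-phenyloxaziridine, O=S(=O)(c1ccccc1)N1OC1c1ccccc1
Why: Enolate hydroxylation with the Davis oxaziridine takes place at C12 because the lactone α-protons are the most acidic and accessible, and the oxidant approaches the enolate face opposite the C14 bridge that carries the hydroazulene, giving the endo alcohol.

**Step 26**
Reactants: 34 the hydroxy lactone
Product: 35 the target CNP0215240.1
Conditions: Ac2O, pyridine, DMAP (cat.), CH2Cl2, 0 °C → rt
Reagents that add atoms: acetic anhydride, CC(=O)OC(C)=O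
Why: DMAP-catalysed acetylation of the secondary alcohol gives the target without touching the acylal or the methyl ester.

**Compound list**
1 | methyl 2-oxocyclopentane-1-carboxylate | COC(=O)C1CCCC1=O | starting material
2 | prop-2-en-1-ol | C=CCO | starting material
3 | allyl 2-oxocyclopentane-1-carboxylate | C=CCOC(=O)C1CCCC1=O | intermediate
4 | allyl 1-methyl-2-oxocyclopentane-1-carboxylate (racemic) | C=CCOC(=O)C1(C)CCCC1=O | intermediate
5 | (S)-2-allyl-2-methylcyclopentan-1-one | O=C1CCC[C@@]1(C)CC=C | intermediate
6 | (5S)-5-allyl-5-methylcyclopent-1-en-1-yl trifluoromethanesulfonate | O=S(=O)(OC1=CCC[C@@]1(C)CC=C)C(F)(F)F | intermediate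
7 | 2-[(1S)-1-methyl-2-(trifluoromethanesulfonyloxy)cyclopent-2-en-1-yl]acetaldehyde | O=S(=O)(OC1=CCC[C@@]1(C)CC=O)C(F)(F)F | intermediate
8 | 2-[(1S)-1-methyl-2-(trifluoromethanesulfonyloxy)cyclopent-2-en-1-yl]ethan-1-ol | O=S(=O)(OC1=CCC[C@@]1(C)CCO)C(F)(F)F | intermediate
9 | (5S)-5-[2-(tert-butyldiphenylsilyloxy)ethyl]-5-methylcyclopent-1-en-1-yl trifluoromethanesulfonate | O=S(=O)(OC1=CCC[C@@]1(C)CCO[Si](c1ccccc1)(c1ccccc1)C(C)(C)C)C(F)(F)F | intermediate
10 | tributyl(1-ethoxyvinyl)stannane | CCCC[Sn](CCCC)(CCCC)C(=C)OCC | starting material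
11 | tert-butyl{2-[(1S)-2-(1-ethoxyvinyl)-1-methylcyclopent-2-en-1-yl]ethoxy}diphenylsilane | C=C(OCC)C1=CCC[C@@]1(C)CCO[Si](c1ccccc1)(c1ccccc1)C(C)(C)C | intermediate
12 | 1-{(5S)-5-[2-(tert-butyldiphenylsilyloxy)ethyl]-5-methylcyclopent-1-en-1-yl}ethan-1-one | CC(=O)C1=CCC[C@@]1(C)CCO[Si](c1ccccc1)(c1ccccc1)C(C)(C)C | intermediate
13 | trimethyl(3-methylbut-2-en-1-yl)silane | CC(C)=CC[Si](C)(C)C | starting material
14 | 1-{(1R,2R,5S)-5-[2-(tert-butyldiphenylsilyloxy)ethyl]-5-methyl-2-(2-methylbut-3-en-2-yl)cyclopentyl}ethan-1-one | CC(=O)[C@@H]1[C@H](C(C)(C)C=C)CC[C@@]1(C)CCO[Si](c1ccccc1)(c1ccccc1)C(C)(C)C | intermediate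
15 | isopropenyl analogue of 14 (acetyl replaced by prop-1-en-2-yl) | CC(=C)[C@@H]1[C@H](C(C)(C)C=C)CC[C@@]1(C)CCO[Si](c1ccccc1)(c1ccccc1)C(C)(C)C | intermediate
16 | catechol boronate at C2 of 15 | CC(=C)[C@@H]1[C@H](C(C)(C)CCB2Oc3ccccc3O2)CC[C@@]1(C)CCO[Si](c1ccccc1)(c1ccccc1)C(C)(C)C | intermediate
17 | primary C2 alcohol | CC(=C)[C@@H]1[C@H](C(C)(C)CCO)CC[C@@]1(C)CCO[Si](c1ccccc1)(c1ccccc1)C(C)(C)C | intermediate
18 | C2 aldehyde, ene precursor | CC(=C)[C@@H]1[C@H](C(C)(C)CC=O)CC[C@@]1(C)CCO[Si](c1ccccc1)(c1ccccc1)C(C)(C)C | intermediate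
19 | 8-[2-(tert-butyldiphenylsilyloxy)ethyl]-4,4,8-trimethyl-10-methylene-cis-hydroazulen-2-ol (C2 epimers) | C=C1CC(O)CC(C)(C)[C@@H]2CC[C@@](C)(CCO[Si](c3ccccc3)(c3ccccc3)C(C)(C)C)[C@H]12 | intermediate
20 | C2 O-thiocarbonylimidazolide of 19 | C=C1CC(OC(=S)n3ccnc3)CC(C)(C)[C@@H]2CC[C@@](C)(CCO[Si](c3ccccc3)(c3ccccc3)C(C)(C)C)[C@H]12 | intermediate
21 | tert-butyl[2-(4,4,8-trimethyl-10-methylene-cis-hydroazulen-8-yl)ethoxy]diphenylsilane | C=C1CCCC(C)(C)[C@@H]2CC[C@@](C)(CCO[Si](c3ccccc3)(c3ccccc3)C(C)(C)C)[C@H]12 | intermediate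
22 | 2-(4,4,8-trimethyl-10-methylene-cis-hydroazulen-8-yl)ethan-1-ol | C=C1CCCC(C)(C)[C@@H]2CC[C@@](C)(CCO)[C@H]12 | intermediate
23 | 2-(4,4,8-trimethyl-10-methylene-cis-hydroazulen-8-yl)acetaldehyde | C=C1CCCC(C)(C)[C@@H]2CC[C@@](C)(CC=O)[C@H]12 | intermediate
24 | dimethyl acetal of 23 | C=C1CCCC(C)(C)[C@@H]2CC[C@@](C)(CC(OC)OC)[C@H]12 | intermediate
25 | 8-(2-methoxyethenyl)-4,4,8-trimethyl-10-methylene-cis-hydroazulene (E/Z) | C=C1CCCC(C)(C)[C@@H]2CC[C@@](C)(C=COC)[C@H]12 | intermediate
26 | (R)-but-3-ene-1,2-diol | OC[C@H](O)C=C | starting material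
27 | tert-butyl acrylate | C=CC(=O)OC(C)(C)C | starting material
28 | tert-butyl (R,E)-4,5-dihydroxypent-2-enoate | OC[C@H](O)/C=C/C(=O)OC(C)(C)C | intermediate
29 | (R,E)-5-tert-butoxy-2-hydroxy-5-oxopent-3-enoic acid | OC(=O)[C@H](O)/C=C/C(=O)OC(C)(C)C | intermediate
30 | 1-tert-butyl 5-methyl (R,E)-4-hydroxypent-2-enedioate | COC(=O)[C@H](O)/C=C/C(=O)OC(C)(C)C | intermediate
31 | mixed iodoacetal (mixture at C14, C15) | C=C1CCCC(C)(C)[C@@H]2CC[C@@](C)(C(I)C(OC)O[C@H](/C=C/C(=O)OC(C)(C)C)C(=O)OC)[C@H]12 | intermediate
32 | tetrahydrofuran methyl acetal (C15 epimers) | C=C1CCCC(C)(C)[C@@H]2CC[C@@](C)([C@@H]3C(OC)O[C@@H](C(=O)OC)[C@@H]3CC(=O)OC(C)(C)C)[C@H]12 | intermediate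
33 | bicyclic lactone (C12 unsubstituted) | C=C1CCCC(C)(C)[C@@H]2CC[C@@](C)([C@@H]3[C@@H]4OC(=O)C[C@H]3[C@H](C(=O)OC)O4)[C@H]12 | intermediate
34 | C12 endo hydroxy lactone | C=C1CCCC(C)(C)[C@@H]2CC[C@@](C)([C@@H]3[C@@H]4OC(=O)[C@@H](O)[C@H]3[C@H](C(=O)OC)O4)[C@H]12 | intermediate
35 | CNP0215240.1 | C=C1CCCC(C)(C)[C@@H]2CC[C@@](C)([C@@H]3[C@@H]4OC(=O)[C@@H](OC(C)=O)[C@H]3[C@H](C(=O)OC)O4)[C@H]12 | target

**Step count and risks**
Total step count: 26. Longest linear sequence: 23 steps (steps 1–18 and 22–26 from compound 1); steps 19–21 make alcohol 30 in a convergent branch.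

Steps most likely to fail:

1. Step 12 (key step). The seven-membered closure may be too slow, so that chloride capture of the zwitterion, oligomerisation or aldehyde decomposition take over. Fallback: replace the ene reaction by an allylsilane-terminated cyclisation. It sets out from ketone 14. Kinetic enolisation at the methyl group (LiN(SiMe3)2, PhNTf2) gives the enol triflate F1. Kumada coupling with Me3SiCH2MgCl and Pd(PPh3)4 gives the allylsilane F2. Rhodium-catalysed hydroboration–oxidation of the vinyl group gives the alcohol F3, and Dess–Martin oxidation gives the aldehyde F4. BF3·OEt2 at −78 °C then closes the ring by intramolecular Hosomi–Sakurai reaction and comes back to the route at 19.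

2. Step 8. Facial discrimination at C5 between the methyl group and the silyloxyethyl arm on the remote C8 centre may be poor, giving the C5/C9 epimeric pair.

3. Step 23. The bulky tert-alkyl substituent on the C14 radical may take the outside position in the chair transition state, so that facial selectivity at C14 is poor or reversed. Fallback: set C14 by hydrogen-atom transfer after the ring is closed. It sets out from aldehyde 23. Enamine-mediated α-chlorination (N-chlorosuccinimide, pyrrolidine cat.) gives the chloro aldehyde F5; HC(OMe)3/PPTS gives the chloro acetal F6; Me3SiOTf/iPr2NEt gives the chloro enol ether F7; NIS and alcohol 30 give the geminal chloro-iodo acetal F8. With excess Bu3SnH and AIBN in toluene at 110 °C the iodide reacts first and the α-chloro radical cyclises 5-exo to the tertiary chloride F9. Its reduction in the same flask forms the ring radical at C14, which takes hydrogen on the face anti to the adjacent C13 side chain, and the route is rejoined at 32.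

**Further compounds**
F1 | step 12 | enol triflate from the methyl ketone of 14 | C=C(OS(=O)(=O)C(F)(F)F)[C@@H]1[C@H](C(C)(C)C=C)CC[C@@]1(C)CCO[Si](c1ccccc1)(c1ccccc1)C(C)(C)C
F2 | step 12 | 2-(trimethylsilylmethyl)vinyl allylsilane | C=C(C[Si](C)(C)C)[C@@H]1[C@H](C(C)(C)C=C)CC[C@@]1(C)CCO[Si](c1ccccc1)(c1ccccc1)C(C)(C)C
F3 | step 12 | allylsilane primary alcohol | C=C(C[Si](C)(C)C)[C@@H]1[C@H](C(C)(C)CCO)CC[C@@]1(C)CCO[Si](c1ccccc1)(c1ccccc1)C(C)(C)C
F4 | step 12 | allylsilane aldehyde | C=C(C[Si](C)(C)C)[C@@H]1[C@H](C(C)(C)CC=O)CC[C@@]1(C)CCO[Si](c1ccccc1)(c1ccccc1)C(C)(C)C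
F5 | step 23 | α-chloro aldehyde (C14 epimers) | C=C1CCCC(C)(C)[C@@H]2CC[C@@](C)(C(Cl)C=O)[C@H]12
F6 | step 23 | α-chloro dimethyl acetal | C=C1CCCC(C)(C)[C@@H]2CC[C@@](C)(C(Cl)C(OC)OC)[C@H]12
F7 | step 23 | chloro enol ether (E/Z) | C=C1CCCC(C)(C)[C@@H]2CC[C@@](C)(C(Cl)=COC)[C@H]12
F8 | step 23 | geminal chloro-iodo mixed acetal | C=C1CCCC(C)(C)[C@@H]2CC[C@@](C)(C(Cl)(I)C(OC)O[C@H](/C=C/C(=O)OC(C)(C)C)C(=O)OC)[C@H]12
F9 | step 23 | tertiary C14 chloride of the tetrahydrofuran acetal | C=C1CCCC(C)(C)[C@@H]2CC[C@@](C)(C3(Cl)C(OC)O[C@@H](C(=O)OC)[C@@H]3CC(=O)OC(C)(C)C)[C@H]12
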